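Locants used throughout: the naphthalene half is C1–C8a (ring A = C1–C4, C4a, C8a; ring B = C4a–C8a); the dihydronaphthalene half is primed (ring C = the arene C4a'–C8a'; ring D = C1'–C4', C4a', C8a').

## Analysis of the target

Target 19 is a 7,7'-linked biaryl of two units with the same carbon skeleton. Rings A and B form a 2-acetyl-1,8-dihydroxy-3-methylnaphthalene; rings C and D form the same skeleton at the 1',2'-dihydro-1'-ol oxidation level. There are two adjacent stereocentres, C1' (S, carbinol) and C2' (R, acetyl-bearing), trans to each other on ring D. The C7–C7' axis has only two ortho substituents and is not a stereo-element. Ring D is a β-hydroxy ketone: C1'–OH is benzylic, and C2'–H is both α to the ketone and allylic to C3'=C4', so dehydration would aromatise ring D, C2' can epimerise and the aldol can revert. Ring D therefore has to be closed last, under near-neutral conditions, with no deprotection after it, whereas ring A must be fully aromatic. The difficulty is that two halves of equal constitution need different chemistry. The strategy rests on ring A: OH on C1, acetyl on C2, methyl on C3 and H on C4, fused at C4a–C8a. This is the pattern left when a benzylic carbanion (C4) and an ortho ester carbon (C1) on ring B react with the β- and α-carbons of a four-carbon β-methoxy enone.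

## Retrosynthetic reasoning

**19 ⇒ 17.** The last bond made is C1'–C2'. Cutting it gives 17, with C1' as a formyl group on C8a' and a 2-methyl-4-oxopent-2-enyl arm on C4a'. This is the only cut that creates both stereocentres in one event and leaves nothing to be done to ring D afterwards. A cut at C3'=C4' or C4'–C4a' would leave the labile hydroxy ketone in an open chain that must survive further steps. The forward reaction must bring the α-carbon of the enone (C2') onto the aldehyde through dienamine 18, fix C1' as S and C2' as R, and stop before dehydration. Every double-bond isomer of the arm gives the same dienamine, so the arm need not be geometrically pure.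

**17 ⇒ 15 + 16.** The arm is cut at its C=C bond into the methallyl group of 15 and vinyl ketone 16 (olefin cross-metathesis). A carbonyl olefination at this bond was rejected: a stabilised ylide or phosphonate would have to attack an enolisable benzyl methyl ketone, and the aldehyde on C8a' would react first. Metathesis touches neither the aldehyde nor the phenols.

**15 ⇒ 13 + 14.** The C4a'–C4' bond is cut into aryl chloride 13 and allylstannane 14 (Stille coupling). The chlorine has been carried from 5 as a silent handle, and the ortho formyl group of 13 activates it.

**13 ⇒ 12.** The C8a'–C1' bond is cut (magnesium-directed ortho-formylation). In 12 both ortho positions of the C1 and C8 hydroxyls are substituted, so the C8' hydroxyl can only direct to C8a'. No selective protection is needed.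

**12 ⇒ 11.** The O–CH3 bonds at C8 and C8' are cleaved directly after the annulation, while the molecule contains nothing acid-sensitive. From there the route runs without protecting groups, so no deprotection follows closure of ring D.

**11 ⇒ 6 + 7.** Ring A is cut at C3–C4 and C1–C2. This returns biaryl toluate 6 (ring-B methyl carbon becomes C4, ester carbon becomes C1) and enone 7 (β-carbon becomes C3 with its methyl, α-carbon becomes C2 with the acetyl). This cut delivers hydroxyl, acetyl and methyl in their final positions in one operation and at the aromatic oxidation level. Acetylation of a preformed naphthol would have to choose between C2 and C4. Forward, lateral anion 8 must add to 7 in the conjugate sense, enolate 9 must close onto the hindered ester to give 10, and both methoxy groups must leave.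

**6 ⇒ 4 + 5.** The C7–C7' bond is cut into bromide 4 and boronic acid 5 (Suzuki–Miyaura coupling). Coupling before the annulation keeps palladium chemistry away from the free naphthol. The halogens are differentiated by reactivity: bromine on ring B couples, chlorine on ring C stays.

**4 ⇒ 3 ⇒ 2 ⇒ 1.** The ester carbon is introduced as a formyl group at the one free ortho position of phenol 1, between the hydroxyl and the methyl group. The 1,2,3-relationship of methyl, ester and oxygen needed for the annulation is thus fixed by the substitution pattern of 1, not by a selective reaction.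

## Alternatives that were turned down

**Alternative 1:** Both rings D of a symmetrical dimer are cut at C1'–C2', leading back to the symmetrical bis(enone) dialdehyde A1. Forward, a chiral amine converts both arms of A1 into dienamines and closes two rings to the C2-symmetric bis(dihydronaphthalenol) A2. One of the two carbinols of A2 is then oxidised so that this half tautomerises to the naphthol.
- For: A1 is accessible by homocoupling, the sequence is shorter than the chosen one, and a double closure with one catalyst raises the enantiopurity of the C2-symmetric product because mismatched material ends up as a separable meso isomer. On step count and on enantiopurity this plan is stronger.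
- Against: the two benzylic carbinols of A2 are homotopic, so mono-oxidation can only be statistical. Any oxidant or base strong enough is also likely to trigger dehydration, which gives a naphthalene lacking the C1 oxygen. Two of the four stereocentres are made only to be destroyed.
- Comparison: the chosen strategy differentiates the halves by construction. Ring A is made aromatic by annulation, ring D by a single aldol, and no oxidation-state adjustment is needed on a molecule that contains the labile hydroxy ketone.

**Alternative 2:** Ring D is cut at C1'–C2' and C3'–C4' in a [4+2] sense. Forward, isobenzofuran A3 (ring C fused to a furan, generated in situ) adds to bromo enone A4 under a chiral boron Lewis acid to give the oxygen-bridged endo adduct A5. Reductive opening of the β-bromo ether then releases C1'–OH and C3'=C4' together, and three allyl ethers are removed.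
- For: both stereocentres arise in one concerted step. The endo rule gives the trans relationship and the bridge carries the C1' oxygen, so relative configuration is better secured than in an aldol that can equilibrate. On that point this plan is stronger.
- Against: A3 is a fragile diene that must be generated on an elaborate naphthyl arene. A4 is a β,β-disubstituted enone and a poor dienophile. The orientation of A4 (acetyl next to C1' or next to C4') is biased only by a remote alkoxy group. Three allyl ethers must be removed at the end in the presence of the hydroxy ketone. The step count is higher.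
- Comparison: in the chosen route the regiochemistry of ring D is fixed by the ortho relationship of formyl group and arm in 17, and the target is formed in the last step with no protecting group left.

**Alternative 3:** Ring B is cut at C5–C6 and C7–C8. Forward, the lateral anion of toluate A6 adds to α-aryl vinyl sulfone A7, the sulfonyl carbanion closes onto the ester and sulfinate leaves, giving naphthol A8 with the C7–C7' bond already in place.
- For: the two halves are joined while ring B is built, so no cross-coupling is needed. At the biaryl stage it is at least as convergent as the chosen route.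
- Against: A8 lacks the C2 acetyl group. A later C-acylation of an electron-rich 1,8-dioxygenated naphthalene would have to choose C2 over C4 and C5. A6 has two benzylic methyl groups. A7 is a hindered acceptor, and its tertiary carbanion must acylate a hindered ester. All the ring-D work remains.
- Comparison: the chosen annulation installs hydroxyl, acetyl and methyl of ring A in one regiodefined event, and a standard Suzuki–Miyaura coupling supplies the biaryl bond.

Key step: step 5

Assumption: the C7–C7' axis is taken as freely rotating, and the quinine-derived amine of step 10 is taken to give the (1'S,2'R) series; should it give the mirror-image series, the quinidine-derived pseudo-enantiomer would be used under the same conditions.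

## Route

Step 1
Reactants: 1 2-bromo-5-methylphenol
Product: 2 3-bromo-2-hydroxy-6-methylbenzaldehyde
Conditions: MgCl2, Et3N, (CH2O)n, THF, reflux; aq. HCl
Reagents that add atoms: formaldehyde (as paraformaldehyde), C=O
Why: Casnati–Skattebøl ortho-formylation: magnesium coordination at the phenol oxygen delivers formaldehyde to the only free ortho carbon, between OH and CH3, the other being blocked by bromine. 2-Bromophenols are standard substrates for this reaction.

Step 2
Reactants: 2 3-bromo-2-hydroxy-6-methylbenzaldehyde
Product: 3 3-bromo-2-hydroxy-6-methylbenzoic acid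
Conditions: NaClO2, NaH2PO4, 2-methylbut-2-ene, t-BuOH/H2O, 0 °C to rt
Reagents that add atoms: sodium chlorite, [Na+].[O-]Cl=O
Why: Pinnick oxidation of the aldehyde; the alkene scavenger removes hypochlorous acid and so should protect the electron-rich phenol ring from chlorination.

Step 3
Reactants: 3 3-bromo-2-hydroxy-6-methylbenzoic acid
Product: 4 methyl 3-bromo-2-methoxy-6-methylbenzoate
Conditions: MeI, K2CO3, DMF, 40 °C
Reagents that add atoms: iodomethane, CI
Why: Double O-alkylation (Williamson-type) of carboxylate and phenoxide; alkylating the carboxylate avoids the addition to the carbonyl group that makes Fischer esterification of 2,6-disubstituted benzoic acids slow.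

Step 4
Reactants: 4 methyl 3-bromo-2-methoxy-6-methylbenzoate; 5 (4-chloro-2-methoxyphenyl)boronic acid
Product: 6 methyl 3-(4-chloro-2-methoxyphenyl)-2-methoxy-6-methylbenzoate
Conditions: Pd(dppf)Cl2 (3 mol %), K2CO3, 1,4-dioxane/H2O, 85 °C
Reagents that add atoms: none
Why: Suzuki–Miyaura coupling; with a bisphosphine palladium catalyst the C–Br bond of 4 should undergo oxidative addition well before the C–Cl bond of 5, and the doubly ortho-substituted ester resists aqueous carbonate.

Step 5
Reactants: 6 methyl 3-(4-chloro-2-methoxyphenyl)-2-methoxy-6-methylbenzoate; 7 (E)-4-methoxypent-3-en-2-one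
Product: 11 1-[7-(4-chloro-2-methoxyphenyl)-1-hydroxy-8-methoxy-3-methylnaphthalen-2-yl]ethanone, via lithiated toluate 8 (not isolated), via Michael adduct enolate 9 (not isolated), via Claisen adduct 10 (not isolated)
Conditions: LiN(i-Pr)2 (1.3 equiv, commercial solution), THF, −78 °C; then 7, −78 °C to 0 °C; aq. HCl
Reagents that add atoms: none
Why: The hindered amide removes a proton from the methyl group ortho to the ester of 6 and gives 8, an ester-stabilised benzylic anion of ortho-quinodimethane character. Anion 8 adds through carbon to the methoxy-bearing β-carbon of 7 (future C3), forming C3–C4 and enolate 9. The α-carbon of 9 (future C2) then attacks the neighbouring ester in a 6-(enolexo)-exo-trig Claisen closure, forming C1–C2 and ring A as 10 with loss of the ester methoxy group. β-Elimination of the C3 methoxy group and tautomerisation aromatise ring A, so that hydroxyl, acetyl and methyl of 11 follow directly from the polarity of the two partners. The closest known reaction type is the Staunton–Weinreb annulation of toluate anions with β-alkoxy enones, which gives 2-acyl-3-methyl-1-naphthols. No stereocentre is left in 11; those of 10 are transient. The step needs lateral deprotonation in preference to attack on the ester or metalation next to chlorine, and conjugate addition in preference to carbonyl addition or proton transfer from the acetyl methyl group of 7. These are secured by the low temperature, the bulky base used in only slight excess, the doubly ortho-shielded ester, the acidifying ester next to the methyl group and the vinylogous-ester character of 7, while the aryl chloride and methyl ethers are inert at −78 °C.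

Step 6
Reactants: 11 1-[7-(4-chloro-2-methoxyphenyl)-1-hydroxy-8-methoxy-3-methylnaphthalen-2-yl]ethanone
Product: 12 1-[7-(4-chloro-2-hydroxyphenyl)-1,8-dihydroxy-3-methylnaphthalen-2-yl]ethanone
Conditions: BBr3, CH2Cl2, −78 °C to 0 °C; H2O
Reagents that add atoms: none
Why: Lewis-acid cleavage of both aryl methyl ethers (bromide attacks the O-methyl carbon of the boron-complexed ether); the aryl chloride and the chelated aryl ketone are inert. The step is placed here because no alkene, enone or aldehyde is yet present.

Step 7
Reactants: 12 1-[7-(4-chloro-2-hydroxyphenyl)-1,8-dihydroxy-3-methylnaphthalen-2-yl]ethanone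
Product: 13 3-(7-acetyl-1,8-dihydroxy-6-methylnaphthalen-2-yl)-6-chloro-2-hydroxybenzaldehyde
Conditions: MgCl2, Et3N, (CH2O)n, MeCN, 80 °C; aq. HCl
Reagents that add atoms: formaldehyde (as paraformaldehyde), C=O
Why: Casnati–Skattebøl ortho-formylation; the reaction is ortho-specific, and only the C8' hydroxyl has a free ortho carbon (C8a'), those of the C1 and C8 hydroxyls being substituted. A flanking halogen is tolerated by this reaction type, though it should slow it.

Step 8
Reactants: 13 3-(7-acetyl-1,8-dihydroxy-6-methylnaphthalen-2-yl)-6-chloro-2-hydroxybenzaldehyde; 14 tributyl(2-methylprop-2-en-1-yl)stannane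
Product: 15 3-(7-acetyl-1,8-dihydroxy-6-methylnaphthalen-2-yl)-2-hydroxy-6-(2-methylprop-2-en-1-yl)benzaldehyde
Conditions: Pd2(dba)3 (2.5 mol %), [HP(t-Bu)3]BF4 (10 mol %), CsF, 1,4-dioxane, 90 °C
Reagents that add atoms: none
Why: Stille coupling of an aryl chloride, made possible by the bulky electron-rich phosphine and fluoride activation of tin; the ortho formyl group activates the C–Cl bond. Allylstannanes do not add to aldehydes without a Lewis acid, and allyl Stille couplings of 2-halobenzaldehydes are standard.

Step 9
Reactants: 15 3-(7-acetyl-1,8-dihydroxy-6-methylnaphthalen-2-yl)-2-hydroxy-6-(2-methylprop-2-en-1-yl)benzaldehyde; 16 but-3-en-2-one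
Product: 17 3-(7-acetyl-1,8-dihydroxy-6-methylnaphthalen-2-yl)-2-hydroxy-6-[(2E)-2-methyl-4-oxopent-2-en-1-yl]benzaldehyde
Conditions: 16 (excess), second-generation Hoveyda–Grubbs catalyst RuCl2(H2IMes)(=CH-C6H4-2-O-i-Pr) (10 mol %), 1,4-benzoquinone (20 mol %), CH2Cl2, 40 °C
Reagents that add atoms: none
Why: Olefin cross-metathesis between a 1,1-disubstituted alkene and an electron-poor vinyl ketone, neither of which homodimerises readily, so the cross product should dominate. Benzoquinone suppresses migration of the allylic double bond, and the geometry of the new alkene is irrelevant because all isomers give the same dienamine in step 10.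

Step 10
Reactants: 17 3-(7-acetyl-1,8-dihydroxy-6-methylnaphthalen-2-yl)-2-hydroxy-6-[(2E)-2-methyl-4-oxopent-2-en-1-yl]benzaldehyde
Product: 19 1-[(1S,2R)-7-(7-acetyl-1,8-dihydroxy-6-methylnaphthalen-2-yl)-1,8-dihydroxy-3-methyl-1,2-dihydronaphthalen-2-yl]ethanone, via dienamine 18 (not isolated)
Conditions: 9-amino-9-deoxy-epi-quinine (20 mol %), PhCO2H (40 mol %), THF, 0 °C; pH 7 buffer
Reagents that add atoms: none
Why: Proposed new method: the primary amine condenses with the enone carbonyl of 17 (the ring-A acetyl is chelated and flanked on both sides) and loss of an acidic benzylic γ-hydrogen gives the linear dienamine 18, whose α-carbon C2' adds to the aldehyde in a 6-(enolexo)-exo-trig closure, the γ-carbon and the methyl carbon being excluded because they would close four- and eight-membered rings; hydrolysis of the carbon–nitrogen bond then releases 19 and the amine. The protonated quinuclidine nitrogen of the catalyst is expected to hydrogen-bond to the aldehyde oxygen and so present one face of the carbonyl group to the dienamine, which sets C1', and C2' is expected trans to it because only the trans isomer can hold hydroxyl and acetyl both pseudo-axial, away from the C8' oxygen and the C3' methyl group, in the half-chair transition state and product. The closest known reaction types are amine-catalysed 6-enolexo aldolisations of dicarbonyl compounds and dienamine aldol ring closures of aryl-tethered unsaturated aldehydes onto ortho carbonyl groups, neither of which has been shown with an enone donor or stopped at the hydroxy ketone.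

## Compound list

1 | 2-bromo-5-methylphenol | Cc1ccc(Br)c(O)c1 | starting material
2 | 3-bromo-2-hydroxy-6-methylbenzaldehyde | Cc1ccc(Br)c(O)c1C=O | intermediate
3 | 3-bromo-2-hydroxy-6-methylbenzoic acid | Cc1ccc(Br)c(O)c1C(=O)O | intermediate
4 | methyl 3-bromo-2-methoxy-6-methylbenzoate | COC(=O)c1c(C)ccc(Br)c1OC | intermediate
5 | (4-chloro-2-methoxyphenyl)boronic acid | COc1cc(Cl)ccc1B(O)O | starting material
6 | methyl 3-(4-chloro-2-methoxyphenyl)-2-methoxy-6-methylbenzoate | COC(=O)c1c(C)ccc(-c2ccc(Cl)cc2OC)c1OC | intermediate
7 | (E)-4-methoxypent-3-en-2-one | CO/C(C)=C/C(C)=O | starting material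
8 | lithiated toluate: methyl 3-(4-chloro-2-methoxyphenyl)-6-(lithiomethyl)-2-methoxybenzoate | COC(=O)c1c(C[Li])ccc(-c2ccc(Cl)cc2OC)c1OC | intermediate
9 | Michael adduct enolate: lithium enolate of methyl 3-(4-chloro-2-methoxyphenyl)-2-methoxy-6-(2-methoxy-2-methyl-4-oxopentyl)benzoate (racemic, enolate geometry not fixed) | COC(=O)c1c(CC(C)(OC)C=C(C)O[Li])ccc(-c2ccc(Cl)cc2OC)c1OC | intermediate
10 | Claisen adduct: 2-acetyl-7-(4-chloro-2-methoxyphenyl)-3,8-dimethoxy-3-methyl-3,4-dihydronaphthalen-1(2H)-one (diastereomer mixture, present as its enolate) | CC(=O)C1C(=O)c2c(OC)c(-c3ccc(Cl)cc3OC)ccc2CC1(C)OC | intermediate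
11 | 1-[7-(4-chloro-2-methoxyphenyl)-1-hydroxy-8-methoxy-3-methylnaphthalen-2-yl]ethanone | CC(=O)c1c(C)cc2ccc(-c3ccc(Cl)cc3OC)c(OC)c2c1O | intermediate
12 | 1-[7-(4-chloro-2-hydroxyphenyl)-1,8-dihydroxy-3-methylnaphthalen-2-yl]ethanone | CC(=O)c1c(C)cc2ccc(-c3ccc(Cl)cc3O)c(O)c2c1O | intermediate
13 | 3-(7-acetyl-1,8-dihydroxy-6-methylnaphthalen-2-yl)-6-chloro-2-hydroxybenzaldehyde | CC(=O)c1c(C)cc2ccc(-c3ccc(Cl)c(C=O)c3O)c(O)c2c1O | intermediate
14 | tributyl(2-methylprop-2-en-1-yl)stannane | C=C(C)C[Sn](CCCC)(CCCC)CCCC | starting material
15 | 3-(7-acetyl-1,8-dihydroxy-6-methylnaphthalen-2-yl)-2-hydroxy-6-(2-methylprop-2-en-1-yl)benzaldehyde | CC(=O)c1c(C)cc2ccc(-c3ccc(CC(C)=C)c(C=O)c3O)c(O)c2c1O | intermediate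
16 | but-3-en-2-one | C=CC(C)=O | starting material
17 | 3-(7-acetyl-1,8-dihydroxy-6-methylnaphthalen-2-yl)-2-hydroxy-6-[(2E)-2-methyl-4-oxopent-2-en-1-yl]benzaldehyde | CC(=O)/C=C(\C)Cc1ccc(-c2ccc3cc(C)c(C(C)=O)c(O)c3c2O)c(O)c1C=O | intermediate
18 | dienamine of 17 with (8S,9S)-9-amino-9-deoxy-epi-quinine at the enone carbonyl, C3'=C4' Z (C2' cis to ring C), enamine C=C geometry not fixed | COc1ccc2nccc([C@@H]([C@@H]3C[C@@H]4CCN3C[C@@H]4C=C)NC(C)=C/C(C)=C\c3ccc(-c4ccc5cc(C)c(C(C)=O)c(O)c5c4O)c(O)c3C=O)c2c1 | intermediate
19 | 1-[(1S,2R)-7-(7-acetyl-1,8-dihydroxy-6-methylnaphthalen-2-yl)-1,8-dihydroxy-3-methyl-1,2-dihydronaphthalen-2-yl]ethanone | CC(=O)c1c(C)cc2ccc(-c3ccc4c(c3O)[C@@H](O)[C@H](C(C)=O)C(C)=C4)c(O)c2c1O | target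

## Step count and least certain steps

Total step count: 10. Longest linear sequence: 10 steps (1 to 19); 5, 7, 14 and 16 enter as purchased reagents.

**Step 10 (proposed new method).**
- What may go wrong: loss of water across C1'–C2' after ring closure, through the same enamine and driven by aromatisation of ring D; insufficient facial discrimination at the aldehyde; epimerisation at C2'; and sequestration of the catalyst by reversible imine formation with the salicylaldehyde.

**Step 5 (key step).**
- What may go wrong: proton transfer from the acetyl methyl group of 7 to anion 8, which quenches the anion; addition of 8 to the carbonyl carbon instead of the β-carbon; and metalation between methoxy and chlorine on ring C with subsequent aryne formation on warming.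
- Fallback: the route sets out from 6 and uses an acceptor without ketone α-hydrogens. Anion 8 is combined with methyl (E)-3-methoxybut-2-enoate in the same annulation to give methyl 7-(4-chloro-2-methoxyphenyl)-1-hydroxy-8-methoxy-3-methylnaphthalene-2-carboxylate F1. Saponification (LiOH, aq. THF) gives 7-(4-chloro-2-methoxyphenyl)-1-hydroxy-8-methoxy-3-methylnaphthalene-2-carboxylic acid F2. Excess MeLi in THF at 0 °C converts the lithium carboxylate into the methyl ketone, returning to 11.

**Step 7.**
- What may go wrong: aldol-type reaction of formaldehyde, or of the product aldehyde, at the magnesium-chelated acetyl methyl group; and slow formylation because chlorine deactivates C8a' and the peri-diol binds magnesium.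
- Fallback: the formyl group is introduced before the ketone exists. The route sets out from 4, which is coupled with (4-chloro-2-hydroxyphenyl)boronic acid under the conditions of step 4 to give methyl 3-(4-chloro-2-hydroxyphenyl)-2-methoxy-6-methylbenzoate F3. Magnesium-mediated formylation of its single phenol gives methyl 3-(4-chloro-3-formyl-2-hydroxyphenyl)-2-methoxy-6-methylbenzoate F4. MeI/K2CO3 gives methyl 3-(4-chloro-3-formyl-2-methoxyphenyl)-2-methoxy-6-methylbenzoate F5. HC(OMe)3/TsOH in MeOH gives methyl 3-[4-chloro-3-(dimethoxymethyl)-2-methoxyphenyl]-2-methoxy-6-methylbenzoate F6. Annulation of F6 with 7 as in step 5 gives 1-{7-[4-chloro-3-(dimethoxymethyl)-2-methoxyphenyl]-1-hydroxy-8-methoxy-3-methylnaphthalen-2-yl}ethanone F7. BBr3 followed by aqueous work-up cleaves both methyl ethers and the acetal and returns to 13.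

**Step 8.**
- What may go wrong: catalyst deactivation by phenoxide or salicylaldehyde chelation, slow oxidative addition, and allyl transfer to the neighbouring aldehyde.
- Fallback: the order of arm and formyl group is reversed. The route sets out from 12, which has no aldehyde, and a Suzuki–Miyaura coupling with 2-methylallylboronic acid pinacol ester (Pd(OAc)2, SPhos, K3PO4, THF/H2O) gives 1-{1,8-dihydroxy-7-[2-hydroxy-4-(2-methylprop-2-en-1-yl)phenyl]-3-methylnaphthalen-2-yl}ethanone F8. Magnesium-mediated formylation of F8, now at a position flanked by an alkyl arm as in step 1, returns to 15.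

## Further compounds

F1 | step 5 | methyl 7-(4-chloro-2-methoxyphenyl)-1-hydroxy-8-methoxy-3-methylnaphthalene-2-carboxylate | COC(=O)c1c(C)cc2ccc(-c3ccc(Cl)cc3OC)c(OC)c2c1O
F2 | step 5 | 7-(4-chloro-2-methoxyphenyl)-1-hydroxy-8-methoxy-3-methylnaphthalene-2-carboxylic acid | OC(=O)c1c(C)cc2ccc(-c3ccc(Cl)cc3OC)c(OC)c2c1O
F3 | step 7 | methyl 3-(4-chloro-2-hydroxyphenyl)-2-methoxy-6-methylbenzoate | COC(=O)c1c(C)ccc(-c2ccc(Cl)cc2O)c1OC
F4 | step 7 | methyl 3-(4-chloro-3-formyl-2-hydroxyphenyl)-2-methoxy-6-methylbenzoate | COC(=O)c1c(C)ccc(-c2ccc(Cl)c(C=O)c2O)c1OC
F5 | step 7 | methyl 3-(4-chloro-3-formyl-2-methoxyphenyl)-2-methoxy-6-methylbenzoate | COC(=O)c1c(C)ccc(-c2ccc(Cl)c(C=O)c2OC)c1OC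
F6 | step 7 | methyl 3-[4-chloro-3-(dimethoxymethyl)-2-methoxyphenyl]-2-methoxy-6-methylbenzoate | COC(=O)c1c(C)ccc(-c2ccc(Cl)c(C(OC)OC)c2OC)c1OC
F7 | step 7 | 1-{7-[4-chloro-3-(dimethoxymethyl)-2-methoxyphenyl]-1-hydroxy-8-methoxy-3-methylnaphthalen-2-yl}ethanone | CC(=O)c1c(C)cc2ccc(-c3ccc(Cl)c(C(OC)OC)c3OC)c(OC)c2c1O
F8 | step 8 | 1-{1,8-dihydroxy-7-[2-hydroxy-4-(2-methylprop-2-en-1-yl)phenyl]-3-methylnaphthalen-2-yl}ethanone | CC(=O)c1c(C)cc2ccc(-c3ccc(CC(C)=C)cc3O)c(O)c2c1O
A1 | alternative 1 | 2,2'-dihydroxy-4,4'-bis[(2E)-2-methyl-4-oxopent-2-en-1-yl]biphenyl-3,3'-dicarbaldehyde | CC(=O)/C=C(\C)Cc1ccc(-c2ccc(C/C(C)=C/C(C)=O)c(C=O)c2O)c(O)c1C=O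
A2 | alternative 1 | C2-symmetric 7,7'-bis[(1S,2R)-2-acetyl-1,8-dihydroxy-3-methyl-1,2-dihydronaphthalene] | Oc1c(-c2ccc3c(c2O)[C@@H](O)[C@H](C(C)=O)C(C)=C3)ccc2c1[C@@H](O)[C@H](C(C)=O)C(C)=C2
A3 | alternative 2 | 1-{1,8-bis(allyloxy)-7-[4-(allyloxy)-2-benzofuran-5-yl]-3-methylnaphthalen-2-yl}ethanone | CC(=O)c1c(C)cc2ccc(-c3ccc4cocc4c3OCC=C)c(OCC=C)c2c1OCC=C
A4 | alternative 2 | (Z)-4-bromopent-3-en-2-one | C/C(Br)=C/C(C)=O
A5 | alternative 2 | endo-acetyl 3'-bromo-1',4'-epoxy-1',2',3',4'-tetrahydronaphthalene cycloadduct of A3 and A4 (tris-allyl ether) | CC(=O)c1c(C)cc2ccc(-c3ccc4c(c3OCC=C)[C@@H]5[C@H](C(C)=O)[C@](C)(Br)[C@H]4O5)c(OCC=C)c2c1OCC=C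
A6 | alternative 3 | methyl 2-methoxy-4,6-dimethylbenzoate | COC(=O)c1c(C)cc(C)cc1OC
A7 | alternative 3 | 4-chloro-2-methoxy-1-[1-(phenylsulfonyl)ethenyl]benzene | C=C(c1ccc(Cl)cc1OC)S(=O)(=O)c1ccccc1
A8 | alternative 3 | 2-(4-chloro-2-methoxyphenyl)-8-methoxy-6-methylnaphthalen-1-ol | COc1cc(C)cc2ccc(-c3ccc(Cl)cc3OC)c(O)c12
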